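**Assumptions (one line each)**
- The target has no sp3 stereocentres, so "single enantiomer" is moot. Its stereochemistry is nine E trisubstituted alkenes in a decaprenyl chain (ten isoprene units, the last being the terminal dimethylallyl). Ring: 2-methoxy-5-methyl-6-decaprenyl-1,4-benzoquinone (demethoxyubiquinone-10).
- All-trans-decaprenol (C50) is taken as commercially available from specialty suppliers.

**Retrosynthesis**
1. The quinone comes from oxidative demethylation of a para-dimethoxy arene (CAN), which leaves the third, meta-related OMe in place.
2. The C(aryl)–C(allyl) bond is made by Cu-mediated SN2 coupling of an aryllithium with all-E decaprenyl bromide. This keeps all nine E alkenes intact.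
3. The aryl bromide is made regioselectively from 2,4-dimethoxytoluene by formylation at C5, Dakin oxidation to the phenol, and OH-directed ortho-bromination into the only free position next to the methyl.
4. The only ring is the pre-existing benzene. The quinone is unmasked in the last step.

**Route**

Step 1
Reactants: 1 (2,4-dimethoxytoluene)
Product: 2 (2,4-dimethoxy-5-methylbenzaldehyde)
Conditions: POCl3, DMF, 0 → 60 °C; then aq. NaOAc
Reagents that add atoms: DMF, CN(C)C=O (source of the CHO group)
Why: Vilsmeier–Haack formylation goes to C5, which is para to one OMe and ortho to the other. C3 is hindered and C6 is meta to both OMe groups.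

Step 2
Reactants: 2
Product: 3 (2,4-dimethoxy-5-methylphenol)
Conditions: mCPBA (1.2 equiv), CH2Cl2, 0 °C → rt; then K2CO3, MeOH
Reagents that add atoms: mCPBA, O=C(OO)c1cccc(Cl)c1 (supplies the inserted O)
Why: Dakin-type Baeyer–Villiger oxidation. The electron-rich aryl migrates to give the aryl formate, and methanolysis liberates the phenol. No stereocentres are involved.

Step 3
Reactants: 3
Product: 4 (2-bromo-4,6-dimethoxy-3-methylphenol)
Conditions: NBS (1.0 equiv), i-Pr2NH (0.1 equiv), CH2Cl2, −78 °C → rt
Reagents that add atoms: NBS, O=C1CCC(=O)N1Br
Why: Amine-mediated ortho-selective bromination of phenols. The N-bromoamine is H-bonded to the OH and delivers Br to the only free ortho carbon, which sits between OH and Me. This is the position needed for the chain.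

Step 4
Reactants: 4
Product: 5 (2-bromo-3,4,6-trimethoxytoluene)
Conditions: MeI (3 equiv), K2CO3, acetone, reflux
Reagents that add atoms: MeI, CI
Why: Williamson O-methylation caps the phenol so that the later Br/Li exchange is clean. It also creates the para-dimethoxy pair needed for quinone formation.

Step 5
Reactants: 6 (all-trans-decaprenol)
Product: 7 (all-E decaprenyl bromide)
Conditions: PBr3 (0.4 equiv), Et2O, 0 °C, 1 h; use crude and cold
Reagents that add atoms: PBr3, BrP(Br)Br (supplies Br)
Why: Primary allylic alcohol to bromide by SN2 at CH2. The alkenes are untouched and the E geometry is retained.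

Step 6
Reactants: 5 and 7
Product: 8 (2-decaprenyl-3,4,6-trimethoxytoluene)
Conditions: t-BuLi (2 equiv), THF, −78 °C, 30 min; then CuI (0.1 equiv), add 7, −78 °C → rt
Reagents that add atoms: none
Why: Br/Li exchange gives the aryllithium, and Cu catalysis makes the coupling proceed by SN2 at the primary allylic carbon with no allylic transposition. All nine E alkenes are carried through unchanged.

Step 7
Reactants: 8
Product: 9 (target, DMQ10)
Conditions: CAN (3 equiv), MeCN/H2O 4:1, 0 °C, 10–15 min, dark
Reagents that add atoms: water, O (supplies the two carbonyl oxygens)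
Why: CAN oxidative demethylation of the 1,4-dimethoxy pair (C3/C6 OMe of the toluene) gives the p-quinone and loses 2 MeOH. The remaining OMe has no para partner, so it survives. The product is the target with the OMe flanking C=O, the Me and chain adjacent, and the ring CH next to the C=O that is para to the chain-bearing carbon's neighbour.

**Checks**
- Ring: C6 quinone with OMe, H, Me and chain in the target's pattern. Chain carbon is flanked by Me and C=O. The OMe-bearing carbon is next to the other C=O. This matches the target SMILES.
- Atom count: 8 → 9 is ArOMe2 + 2 H2O → quinone + 2 MeOH (plus 2 e⁻, 2 H⁺).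
- Stereochemistry: the nine E alkenes come from decaprenol and are untouched in steps 5–7. Step 7 is mild and short to limit acid-mediated isomerisation or cyclisation.

**Compound list**

| # | Name | SMILES | Role |
|---|---|---|---|
| 1 | 2,4-dimethoxytoluene | Cc1ccc(OC)cc1OC | starting material |
| 2 | 2,4-dimethoxy-5-methylbenzaldehyde | Cc1cc(C=O)c(OC)cc1OC | intermediate |
| 3 | 2,4-dimethoxy-5-methylphenol | Cc1cc(O)c(OC)cc1OC | intermediate |
| 4 | 2-bromo-4,6-dimethoxy-3-methylphenol | Cc1c(Br)c(O)c(OC)cc1OC | intermediate |
| 5 | 2-bromo-3,4,6-trimethoxytoluene | Cc1c(Br)c(OC)c(OC)cc1OC | intermediate |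
| 6 | all-trans-decaprenol | OC/C=C(\C)CC/C=C(\C)CC/C=C(\C)CC/C=C(\C)CC/C=C(\C)CC/C=C(\C)CC/C=C(\C)CC/C=C(\C)CC/C=C(\C)CCC=C(C)C | starting material |
| 7 | all-E decaprenyl bromide | BrC/C=C(\C)CC/C=C(\C)CC/C=C(\C)CC/C=C(\C)CC/C=C(\C)CC/C=C(\C)CC/C=C(\C)CC/C=C(\C)CC/C=C(\C)CCC=C(C)C | intermediate |
| 8 | 2-decaprenyl-3,4,6-trimethoxytoluene | Cc1c(C/C=C(\C)CC/C=C(\C)CC/C=C(\C)CC/C=C(\C)CC/C=C(\C)CC/C=C(\C)CC/C=C(\C)CC/C=C(\C)CC/C=C(\C)CCC=C(C)C)c(OC)c(OC)cc1OC | intermediate |
| 9 | 2-methoxy-5-methyl-6-decaprenyl-1,4-benzoquinone (DMQ10) | COC1=CC(=O)C(C)=C(C/C=C(\C)CC/C=C(\C)CC/C=C(\C)CC/C=C(\C)CC/C=C(\C)CC/C=C(\C)CC/C=C(\C)CC/C=C(\C)CC/C=C(\C)CCC=C(C)C)C1=O | target |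

**Totals:** 7 steps in total, with a longest linear sequence of 6 steps (1→2→3→4→5→6→7 of the compound numbering, i.e. steps 1, 2, 3, 4, 6, 7). Step 5 runs in parallel.

**Three steps most likely to fail**
1. **Step 7 (CAN oxidation).** The polyene is acid- and oxidant-sensitive, and overoxidation or demethylation at the wrong OMe is possible. Fallback: make the 1-OMOM analogue in step 4, and after coupling remove the MOM (PPTS, t-BuOH). Then oxidise the resulting 4-methoxyphenol under neutral conditions (salcomine/O2 or PIFA) instead of using CAN.
2. **Step 3 (ortho-bromination).** C3, between the two OMe groups, may compete. Fallback: skip the bromide. Allylate phenol 3 directly with decaprenol under BF3·OEt2 Friedel–Crafts conditions and separate the regioisomers, which removes steps 3–6 of the bromide sequence but accepts a mixture.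
3. **Step 6 (Cu-mediated coupling).** The long, lipophilic bromide is prone to SN2′ coupling, homocoupling and E/Z erosion. Fallback: transmetalate the aryllithium to ArZnCl and do a Pd(PPh3)4 Negishi coupling with 7, which uses a different mechanism and avoids the organocuprate.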